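## Retrosynthetic overview

1. Kanzonol C is opened at the bond between the ketone carbon and C1' of ring A. The acyl group goes back onto the neighbouring oxygen O2', which gives an isomeric aryl ester, 3-hydroxy-2-prenylphenyl (E)-4-hydroxy-3-prenylcinnamate. The forward step is a photo-Fries rearrangement that ends the synthesis without any protecting group.
2. Enabling feature: ring A is a 2-prenylresorcinol with an oxygen (O2') ortho to the ketone-bearing C1'. In the ester, ring carbon C2 is blocked by the prenyl group, and the open sites C6 (ortho) and C4 (para) are related by the mirror plane through C2 and C5 of the diol. Every productive acyl shift therefore gives the same 2',4'-dihydroxy-3'-prenylphenyl ketone, and the ester O–C(=O) tether is cut in the same event.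
3. The ester comes from a three-component union of 2-prenylresorcinol, Ph3P=C=C=O and 4-hydroxy-3-prenylbenzaldehyde (O–H addition, then Wittig), which sets the E alkene.
4. 2-Prenylresorcinol comes from resorcinol (MOM ethers, directed ortho-metalation at C2, prenyl bromide, acid). The aldehyde comes from 4-hydroxybenzaldehyde by ortho C-prenylation.
5. No ring is formed in the route: both benzene rings are bought, and both prenyl groups are in place before the fragments meet.

Key step: step 6

Remark: the target has no stereocentre and is achiral, so the only stereochemical element to control is the E geometry of the enone double bond.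

## Route

Step 1
Reactants: 1 resorcinol
Product: 2 resorcinol bis(MOM) ether (1,3-bis(methoxymethoxy)benzene)
Conditions: MOMCl (2.4 equiv), i-Pr2NEt (3 equiv), CH2Cl2, 0 °C to rt
Reagents that add atoms: chloromethyl methyl ether (MOMCl), COCCl
Why: O-alkylation of both phenols with the reactive α-chloro ether (acetal protection) gives MOM ethers that later serve as cooperating ortho-directing groups.

Step 2
Reactants: 2 resorcinol bis(MOM) ether, 3 prenyl bromide
Product: 5 2-prenylresorcinol bis(MOM) ether, via aryllithium 4 (not isolated)
Conditions: n-BuLi (1.1 equiv), THF, 0 °C to rt; then 3, −78 °C to rt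
Reagents that add atoms: none
Why: In this directed ortho-metalation the two OMOM groups together steer n-BuLi to C2 between them, and aryllithium 4 is alkylated at the primary carbon of the allylic bromide (SN2).

Step 3
Reactants: 5 2-prenylresorcinol bis(MOM) ether
Product: 6 2-prenylresorcinol
Conditions: cat. aq. HCl, MeOH, 50 °C
Reagents that add atoms: none
Why: Acid-catalysed transacetalisation of the aryl MOM ethers to methanol should be much faster under these mild conditions than protonation of the trisubstituted alkene, so the prenyl group should survive uncyclised.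

Step 4
Reactants: 7 4-hydroxybenzaldehyde, 3 prenyl bromide
Product: 9 4-hydroxy-3-prenylbenzaldehyde, via potassium phenolate 8 (not isolated)
Conditions: KOH (1.0 equiv), H2O, rt; acidic work-up
Reagents that add atoms: none
Why: This is C-alkylation of an ambident phenolate, in which water shields the oxygen by hydrogen bonding so that the ortho carbon attacks the soft allylic bromide, and the two ortho positions are equivalent.

Step 5
Reactants: 6 2-prenylresorcinol, 10 (triphenylphosphoranylidene)ketene, 9 4-hydroxy-3-prenylbenzaldehyde
Product: 12 3-hydroxy-2-prenylphenyl (E)-4-hydroxy-3-prenylcinnamate, via ester ylide 11 (not isolated)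
Conditions: 6 (2.5 equiv, excess recovered), 10 (1.0 equiv), PhMe, 60 °C; then 9 (1.0 equiv), 100 °C
Reagents that add atoms: none
Why: Addition of the phenolic O–H across the cumulated ylide gives stabilised ester ylide 11, whose Wittig olefination of 9 under neutral conditions sets the E double bond (three-component addition/Wittig sequence), while the excess of symmetric diol 6 secures mono-acylation.

Step 6
Reactants: 12 3-hydroxy-2-prenylphenyl (E)-4-hydroxy-3-prenylcinnamate
Product: 16 kanzonol C, via caged radical pair 13 (not isolated), via ortho-dienone 14 (not isolated), via para-dienone 15 (not isolated)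
Conditions: hν (300–310 nm), Ar-sparged PhH (2 mM), FEP flow coil, 20 °C; unreacted 12 recycled
Reagents that add atoms: none
Why: Excitation of the aryl cinnamate cleaves the ArO–C(=O) bond homolytically, the singlet radical pair 13 recombines inside the solvent cage at a ring carbon that carries phenoxyl spin density, and dienone 14 or 15 then tautomerises to the phenol, so that the ester tether is cut and the ketone C–C1' bond is made in one event (photo-Fries rearrangement). The closest known reaction type is the photo-Fries rearrangement of 3-hydroxyphenyl cinnamates to 2',4'-dihydroxychalcones. No ring is closed and no stereocentre is formed; the only stereo-element, the E double bond from step 5, should end up intact because hydrogen-bonded 2'-hydroxychalcones isomerise under light only from Z to E, which corrects any E/Z scrambling that the ester suffers before it rearranges. The step needs regioselectivity, and ring A secures it: recombination at the prenyl-bearing C2 cannot be followed by tautomerisation and is undone by renewed cleavage, recombination at oxygen only returns 12, and C6 (ortho) and C4 (para) are symmetry-equivalent in diol 6, so that 14 and 15 converge on the same ketone 16. It also needs an acyl radical that keeps its CO, which holds here because decarbonylation of a cinnamoyl radical would give a high-energy vinyl radical. The new O–H···O=C hydrogen bond lets 16 lose excitation energy by excited-state proton transfer, and light of 300 nm or longer with exclusion of oxygen should spare the o-prenylphenol units from photocyclisation and from the singlet-oxygen ene reaction.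

## Compound list

1 | resorcinol (benzene-1,3-diol) | Oc1cccc(O)c1 | starting material
2 | 1,3-bis(methoxymethoxy)benzene | COCOc1cccc(OCOC)c1 | intermediate
3 | prenyl bromide (1-bromo-3-methylbut-2-ene) | CC(C)=CCBr | starting material
4 | [2,6-bis(methoxymethoxy)phenyl]lithium | COCOc1cccc(OCOC)c1[Li] | intermediate
5 | 1,3-bis(methoxymethoxy)-2-(3-methylbut-2-en-1-yl)benzene | COCOc1cccc(OCOC)c1CC=C(C)C | intermediate
6 | 2-prenylresorcinol (2-(3-methylbut-2-en-1-yl)benzene-1,3-diol) | CC(C)=CCc1c(O)cccc1O | intermediate
7 | 4-hydroxybenzaldehyde | O=Cc1ccc(O)cc1 | starting material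
8 | potassium 4-formylphenolate | [K+].[O-]c1ccc(C=O)cc1 | intermediate
9 | 4-hydroxy-3-(3-methylbut-2-en-1-yl)benzaldehyde | CC(C)=CCc1cc(C=O)ccc1O | intermediate
10 | (triphenylphosphoranylidene)ketene | O=C=C=P(c1ccccc1)(c1ccccc1)c1ccccc1 | starting material
11 | 3-hydroxy-2-prenylphenyl (triphenylphosphoranylidene)acetate | CC(C)=CCc1c(O)cccc1OC(=O)C=P(c1ccccc1)(c1ccccc1)c1ccccc1 | intermediate
12 | 3-hydroxy-2-(3-methylbut-2-en-1-yl)phenyl (E)-3-[4-hydroxy-3-(3-methylbut-2-en-1-yl)phenyl]prop-2-enoate | CC(C)=CCc1cc(/C=C/C(=O)Oc2cccc(O)c2CC=C(C)C)ccc1O | intermediate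
13 | geminate radical pair: 3-hydroxy-2-prenylphenoxyl and (E)-4-hydroxy-3-prenylcinnamoyl radical | CC(C)=CCc1c(O)cccc1[O].CC(C)=CCc1cc(/C=C/[C]=O)ccc1O | intermediate
14 | 3-hydroxy-2-prenyl-6-[(E)-4-hydroxy-3-prenylcinnamoyl]cyclohexa-2,4-dien-1-one (racemic, transient) | O=C1C(CC=C(C)C)=C(O)C=CC1C(=O)/C=C/c1ccc(O)c(CC=C(C)C)c1 | intermediate
15 | 3-hydroxy-2-prenyl-4-[(E)-4-hydroxy-3-prenylcinnamoyl]cyclohexa-2,5-dien-1-one (racemic, transient) | O=C1C=CC(C(=O)/C=C/c2ccc(O)c(CC=C(C)C)c2)C(O)=C1CC=C(C)C | intermediate
16 | kanzonol C, (E)-1-[2,4-dihydroxy-3-(3-methylbut-2-en-1-yl)phenyl]-3-[4-hydroxy-3-(3-methylbut-2-en-1-yl)phenyl]prop-2-en-1-one | CC(C)=CCc1cc(/C=C/C(=O)c2ccc(O)c(CC=C(C)C)c2O)ccc1O | target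

## Step count and risks

Total step count: 6. Longest linear sequence: 5 steps (steps 1, 2, 3, 5, 6).

**Step 6.** The photoreaction may stall or erode for several reasons.
- Much of the absorbed light can be wasted in E/Z isomerisation of the cinnamate.
- The growing chalcone can screen the ester from the lamp.
- The radicals can leave the cage, so that the acyl part is lost.
- The enoate and the o-prenylphenol units can be drawn into [2+2] cycloaddition or photocyclisation.

The fallback makes the same bond by polar, known chemistry. It sets out from 9 and 5 and comes back at 16. Aldehyde 9 is protected with MOMCl/i-Pr2NEt to 4-(methoxymethoxy)-3-prenylbenzaldehyde F1. A Horner–Wadsworth–Emmons reaction with diethyl [2-(methoxy(methyl)amino)-2-oxoethyl]phosphonate (NaH, THF) then gives the (E)-cinnamic Weinreb amide F2. Bis-MOM ether 5 is lithiated a second time (n-BuLi, TMEDA, THF, 0 °C), now at C4 next to an OMOM group, to give the 4-lithio compound F3. This adds to F2 at −78 °C and, after collapse of the chelate on work-up, should give kanzonol C tris(MOM) ether F4. HCl in MeOH removes the three MOM groups and leads to 16.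

**Step 5.** Three things may go wrong here.
- The acyl group may be handed on among the free phenols.
- The diol may add twice.
- The Wittig step may slow down because the acidic hydroxy-aldehyde protonates the ylide.

The fallback masks the competing phenol and builds the ester by classical acylation. It sets out from 9 and 6 and comes back at 12. A Knoevenagel–Doebner condensation of 9 with malonic acid (pyridine, cat. piperidine, 80 °C) gives (E)-4-hydroxy-3-prenylcinnamic acid F5. TBSCl/imidazole in DMF gives the silyl ether silyl ester F6, and K2CO3 in THF/MeOH/H2O cleaves only the silyl ester to the O-TBS acid F7. Steglich-type coupling (EDC, cat. DMAP, CH2Cl2) with an excess of 6 gives the O-TBS aryl ester F8. Et3N·3HF in THF removes the silyl group without touching the aryl ester and gives 12.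

**Step 4.** O-alkylation and double alkylation may outrun the wanted ortho C-alkylation of the phenolate. The fallback delivers the prenyl group by a sigmatropic shift instead of direct alkylation. It sets out from 7 and comes back at 9. Copper-catalysed O-alkylation of 7 with 3-chloro-3-methylbut-1-yne (cat. CuCl2, DBU, MeCN, 0 °C) gives the 1,1-dimethylpropargyl ether F9. Semihydrogenation over Lindlar catalyst (H2, quinoline, EtOAc) gives the 1,1-dimethylallyl ether F10. Heating in N,N-diethylaniline triggers the aromatic Claisen rearrangement, which places the prenyl group at the ortho carbon and gives 9.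

## Further compounds

F1 | step 6 | 4-(methoxymethoxy)-3-(3-methylbut-2-en-1-yl)benzaldehyde | COCOc1ccc(C=O)cc1CC=C(C)C
F2 | step 6 | (E)-N-methoxy-N-methyl-3-[4-(methoxymethoxy)-3-prenylphenyl]prop-2-enamide | COCOc1ccc(/C=C/C(=O)N(C)OC)cc1CC=C(C)C
F3 | step 6 | [2,4-bis(methoxymethoxy)-3-prenylphenyl]lithium | COCOc1ccc([Li])c(OCOC)c1CC=C(C)C
F4 | step 6 | kanzonol C tris(MOM) ether | COCOc1ccc(/C=C/C(=O)c2ccc(OCOC)c(CC=C(C)C)c2OCOC)cc1CC=C(C)C
F5 | step 5 | (E)-4-hydroxy-3-prenylcinnamic acid | CC(C)=CCc1cc(/C=C/C(=O)O)ccc1O
F6 | step 5 | tert-butyldimethylsilyl (E)-4-(tert-butyldimethylsilyloxy)-3-prenylcinnamate | CC(C)=CCc1cc(/C=C/C(=O)O[Si](C)(C)C(C)(C)C)ccc1O[Si](C)(C)C(C)(C)C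
F7 | step 5 | (E)-4-(tert-butyldimethylsilyloxy)-3-prenylcinnamic acid | CC(C)=CCc1cc(/C=C/C(=O)O)ccc1O[Si](C)(C)C(C)(C)C
F8 | step 5 | 3-hydroxy-2-prenylphenyl (E)-4-(tert-butyldimethylsilyloxy)-3-prenylcinnamate | CC(C)=CCc1cc(/C=C/C(=O)Oc2cccc(O)c2CC=C(C)C)ccc1O[Si](C)(C)C(C)(C)C
F9 | step 4 | 4-[(2-methylbut-3-yn-2-yl)oxy]benzaldehyde | C#CC(C)(C)Oc1ccc(C=O)cc1
F10 | step 4 | 4-[(2-methylbut-3-en-2-yl)oxy]benzaldehyde | C=CC(C)(C)Oc1ccc(C=O)cc1
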